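4 questions stand on two flasks, summer and dusk, and I answer them with one quantity.

all flasks: substrate 20 mM

| run | partner | rival reagent | remark | time |
|---|---|---|---|---|
| alpha | 56 mM | 20 mM | run made earlier |  |
| beta | 170 mM | 20 mM | run made earlier |  |
| summer | 40.0 mM | 20.0 mM |  | 1.5 h |
| dusk | 120 mM | 20.0 mM |  | 1.5 h |

| run | time / min | target / % | substrate / % |
|---|---|---|---|
| alpha | 20.0 | 16.0 | 81.0 |
| alpha | 40.0 | 29.4 | 66.8 |
| alpha | 50.0 | 33.5 | 61.5 |
| alpha | 80.0 | 46.9 | 48.4 |
| alpha | 90.0 | 50.1 | 44.2 |
| beta | 8.00 | 20.2 | 77.6 |
| beta | 25.0 | 48.9 | 48.1 |
| beta | 40.0 | 63.8 | 32.2 |
| beta | 60.0 | 76.9 | 19.0 |
| beta | 90.0 | 87.4 | 8.7 |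

(standard deviation of a reading: 0.5 percentage points)

- the numbers in the tables scatter with a standard deviation of 0.5 percentage points
- candidate steps: substrate + partner -> target; substrate + rival reagent -> side product; rival reagent -> decomposed reagent

1. which of the two there is more of at the end, summer (side product / target)
2. which of the two there is more of at the end, dusk (side product / target)
3. target at the end, in percent of the substrate charged, summer
4. target at the end, in percent of the substrate charged, dusk

Two things hold nearly still late in beta, and I freeze them. The first is the gap, what is missing from substrate plus target, which I read as side product. In beta it reads 4.00% at 40.0 min and 3.90% at 90.0 min, so between those readings substrate goes to target. Alpha ends with a gap of 5.70%.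

The second is c(partner), which in beta moves little because it is charged in excess; this is the pseudo-first-order picture. Between those beta readings substrate falls from 32.2% to 8.7% while c(partner) stands near 155 mM. That gives a reading of 10.1 M⁻¹ h⁻¹, the decay rate of substrate per unit of c(partner). Multiplied by c(partner) and time it is the exposure, and I take target as the substrate outside the gap times one minus the exponential of minus the exposure.

For summer I take alpha's gap and solve two extreme flasks. With c(partner) frozen at its charge, target is 43.0%. With c(partner) frozen at the 31.4 mM which that version leaves, target is 35.8%. The real partner travels from the first level towards the second, so I expect summer's target between them, and the mean level, 35.7 mM, gives me 39.5%. For dusk, whose partner lies between alpha's and beta's, I take the mean gap, 4.80%, and the same steps give 79.9%, then 77.9%. In my reckoning target stands above side product in summer and in dusk.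

The forecast says target for summer and target for dusk, with 39.8% and 77.8%, and it reads from the early halt of side product that “the rival reagent is dying on its own”.

The flasks give 39.4% of target in summer and 77.4% in dusk, with 5.58% and 4.61% of side product.

    substrate + partner → target (k = 10.0 M⁻¹ h⁻¹)
    substrate + rival reagent → side product (k = 10.0 M⁻¹ h⁻¹)
    rival reagent → decomposed reagent (k = 2.90 h⁻¹)

At the end of summer, partner stands at 80.3% of its charge, above the 78.5% of my second extreme. For one more flask, like dusk but with 30 mM of partner, the same rate and alpha's gap give 34.5% at the frozen charge and 31.3% at the mean level, and that flask ends with 31.3% of target.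

(The earlier runs and the new flask were generated by integration from invented constants, noise included.)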